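## Retrosynthetic overview

1. The target comes from its penta-O-silyl ether by global desilylation; no ring is made or broken after the key step.
2. Key disconnection: C3 (flavanone)–C3' (flavone ring B). C3 is used as an enolonium (α-keto cation) equivalent, a 3-bromoflavanone, and C3' as an aryl-zinc. Both carbons are natively nucleophilic (ketone α-carbon, phenol ortho-carbon). The nickel-catalysed union sets C3 trans to the existing C2 centre.
3. Flavanone half: both rings and the C2 (S) centre are taken intact from (S)-naringenin (per-silylation to the enol silane, then NBS).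
4. Flavone half: its pyranone ring is the only ring built, and it is built first (aldol condensation, oxa-Michael closure, dehydrogenation from 2',6'-dihydroxy-4'-methoxyacetophenone and 4-hydroxy-3-iodobenzaldehyde). The iodine marks C3' for zinc insertion.

Assumption: (S)-naringenin is bought as the natural (2S) enantiomer with at least 98% ee (checked by chiral HPLC), and a one-pot operation counts as one step.

Abbreviation: TBS = tert-butyldimethylsilyl.

## Route

Step 1
Reactants: 1 (S)-naringenin [(2S)-5,7-dihydroxy-2-(4-hydroxyphenyl)chroman-4-one]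
Product: 3 (2R,3R)-3-bromo-5,7-bis(tert-butyldimethylsilyloxy)-2-[4-(tert-butyldimethylsilyloxy)phenyl]chroman-4-one (2,3-trans), via tetrasilyl enol ether 2 (not isolated)
Conditions: TBSOTf (4.5 equiv), Et3N (6 equiv), CH2Cl2, −40 → 0 °C; then NBS (1.05 equiv), THF, −78 °C; aqueous NaHCO3 work-up
Reagents that add atoms: tert-butyldimethylsilyl triflate (TBSOTf) CC(C)(C)[Si](C)(C)OS(=O)(=O)C(F)(F)F; N-bromosuccinimide (NBS) O=C1CCC(=O)N1Br
Why: Soft enolisation with a silyl triflate and an amine base silylates the three phenols and turns the ketone into its enol silane without a free enolate, so the C2–O1 bond is not opened and C2 stays S, and electrophilic α-bromination of the enol silane with NBS (much faster than bromination of the silylated aryl rings) then gives the α-bromoketone with bromine anti to the C2 aryl group, although the C3 configuration is not critical because step 4 passes through a planar C3 radical.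

Step 2
Reactants: 4 2',6'-dihydroxy-4'-methoxyacetophenone; 5 4-hydroxy-3-iodobenzaldehyde
Product: 8 3'-iodogenkwanin [5-hydroxy-2-(4-hydroxy-3-iodophenyl)-7-methoxy-4H-chromen-4-one], via chalcone 6 (not isolated), via flavanone 7 (not isolated)
Conditions: pyrrolidine (0.5 equiv), I2 (10 mol%), DMSO, 130 °C
Reagents that add atoms: none
Why: Pyrrolidine-catalysed Claisen–Schmidt aldol condensation gives the 2'-hydroxychalcone, which closes by intramolecular oxa-Michael addition to the flavanone and is dehydrogenated in the same flask by the I2/DMSO couple (α-iodination and loss of HI, DMSO as terminal oxidant) to the flavone, the symmetrical 2',6'-dihydroxy ketone leaving the chelated 5-OH and no stereocentre.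

Step 3
Reactants: 8 3'-iodogenkwanin
Product: 9 5-(tert-butyldimethylsilyloxy)-2-[4-(tert-butyldimethylsilyloxy)-3-iodophenyl]-7-methoxy-4H-chromen-4-one
Conditions: TBSOTf (2.6 equiv), Et3N (4 equiv), CH2Cl2, 0 °C → rt
Reagents that add atoms: tert-butyldimethylsilyl triflate (TBSOTf) CC(C)(C)[Si](C)(C)OS(=O)(=O)C(F)(F)F
Why: Phenol O-silylation with a silyl triflate caps the 4'-OH and the chelated 5-OH, both of which would otherwise protonate the aryl-zinc reagent of step 4.

Step 4
Reactants: 9 5-(tert-butyldimethylsilyloxy)-2-[4-(tert-butyldimethylsilyloxy)-3-iodophenyl]-7-methoxy-4H-chromen-4-one; 3 (2R,3R)-3-bromo-5,7-bis(tert-butyldimethylsilyloxy)-2-[4-(tert-butyldimethylsilyloxy)phenyl]chroman-4-one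
Product: 11 (2S,3R)-5,7-bis(TBS-oxy)-2-[4-(TBS-oxy)phenyl]-3-{2-(TBS-oxy)-5-[5-(TBS-oxy)-7-methoxy-4-oxo-4H-chromen-2-yl]phenyl}chroman-4-one (2,3-trans), via arylzinc iodide 10 (not isolated)
Conditions: 9 (1.3 equiv), Zn dust (activated with BrCH2CH2Br and Me3SiCl), LiCl, THF, 50 °C; then 3 (1.0 equiv), NiCl2(dme) (10 mol%), 2,6-bis(4,4-dimethyl-4,5-dihydrooxazol-2-yl)pyridine (13 mol%), DME/THF, −30 → 0 °C
Reagents that add atoms: none
Why: Nickel-catalysed Negishi α-arylation of a secondary α-bromoketone: LiCl-assisted zinc insertion into the C–I bond fixes the nucleophile at C3', the bromoketone serves as the enolonium (α-keto cation) equivalent so that two natively nucleophilic carbons (ketone α-carbon and phenol ortho-carbon) are joined, and the aryl–nickel species captures the planar C3 radical on the face anti to the equatorial C2 aryl group, which sets C3 as R (2,3-trans, also the thermodynamic epimer) from either C3 epimer of 3 while C2 is untouched.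

Step 5
Reactants: 11 (2S,3R)-penta-O-TBS ether of the target
Product: 12 (2S,3R)-5,7-dihydroxy-3-[2-hydroxy-5-(5-hydroxy-7-methoxy-4-oxo-4H-chromen-2-yl)phenyl]-2-(4-hydroxyphenyl)chroman-4-one (CNP0361110.2)
Conditions: TBAF (6 equiv), AcOH (6 equiv), THF, 0 °C → rt
Reagents that add atoms: none
Why: Fluoride-mediated cleavage of the five aryl silyl ethers (desilylation driven by Si–F bond formation) under acetic acid buffering keeps the freed phenols protonated, so neither retro-oxa-Michael ring opening nor epimerisation at C2 or C3 occurs and the (2S,3R) configuration is carried through unchanged.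

## Compound list

1 | (S)-naringenin, (2S)-5,7-dihydroxy-2-(4-hydroxyphenyl)chroman-4-one | C1C(=O)c2c(O)cc(O)cc2O[C@@H]1c1ccc(O)cc1 | starting material
2 | (2S)-4,5,7-tris(tert-butyldimethylsilyloxy)-2-[4-(tert-butyldimethylsilyloxy)phenyl]-2H-chromene (tetrasilyl enol ether) | C1=C(O[Si](C)(C)C(C)(C)C)c2c(O[Si](C)(C)C(C)(C)C)cc(O[Si](C)(C)C(C)(C)C)cc2O[C@@H]1c1ccc(O[Si](C)(C)C(C)(C)C)cc1 | intermediate
3 | (2R,3R)-3-bromo-5,7-bis(tert-butyldimethylsilyloxy)-2-[4-(tert-butyldimethylsilyloxy)phenyl]chroman-4-one (2,3-trans; a minor C3 epimer is equally usable) | Br[C@H]1C(=O)c2c(O[Si](C)(C)C(C)(C)C)cc(O[Si](C)(C)C(C)(C)C)cc2O[C@@H]1c1ccc(O[Si](C)(C)C(C)(C)C)cc1 | intermediate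
4 | 2',6'-dihydroxy-4'-methoxyacetophenone, 1-(2,6-dihydroxy-4-methoxyphenyl)ethanone | CC(=O)c1c(O)cc(OC)cc1O | starting material
5 | 4-hydroxy-3-iodobenzaldehyde | O=Cc1ccc(O)c(I)c1 | starting material
6 | (E)-1-(2,6-dihydroxy-4-methoxyphenyl)-3-(4-hydroxy-3-iodophenyl)prop-2-en-1-one (chalcone) | COc1cc(O)c(C(=O)/C=C/c2ccc(O)c(I)c2)c(O)c1 | intermediate
7 | racemic 5-hydroxy-2-(4-hydroxy-3-iodophenyl)-7-methoxychroman-4-one (flavanone) | COc1cc(O)c2C(=O)CC(c3ccc(O)c(I)c3)Oc2c1 | intermediate
8 | 3'-iodogenkwanin, 5-hydroxy-2-(4-hydroxy-3-iodophenyl)-7-methoxy-4H-chromen-4-one | COc1cc(O)c2c(=O)cc(-c3ccc(O)c(I)c3)oc2c1 | intermediate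
9 | 5-(tert-butyldimethylsilyloxy)-2-[4-(tert-butyldimethylsilyloxy)-3-iodophenyl]-7-methoxy-4H-chromen-4-one | COc1cc(O[Si](C)(C)C(C)(C)C)c2c(=O)cc(-c3ccc(O[Si](C)(C)C(C)(C)C)c(I)c3)oc2c1 | intermediate
10 | {2-(tert-butyldimethylsilyloxy)-5-[5-(tert-butyldimethylsilyloxy)-7-methoxy-4-oxo-4H-chromen-2-yl]phenyl}zinc iodide (LiCl adduct in THF) | COc1cc(O[Si](C)(C)C(C)(C)C)c2c(=O)cc(-c3ccc(O[Si](C)(C)C(C)(C)C)c([Zn]I)c3)oc2c1 | intermediate
11 | (2S,3R)-5,7-bis(tert-butyldimethylsilyloxy)-2-[4-(tert-butyldimethylsilyloxy)phenyl]-3-{2-(tert-butyldimethylsilyloxy)-5-[5-(tert-butyldimethylsilyloxy)-7-methoxy-4-oxo-4H-chromen-2-yl]phenyl}chroman-4-one (2,3-trans) | COc1cc(O[Si](C)(C)C(C)(C)C)c2c(=O)cc(-c3ccc(O[Si](C)(C)C(C)(C)C)c([C@H]4C(=O)c5c(O[Si](C)(C)C(C)(C)C)cc(O[Si](C)(C)C(C)(C)C)cc5O[C@@H]4c4ccc(O[Si](C)(C)C(C)(C)C)cc4)c3)oc2c1 | intermediate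
12 | (2S,3R)-5,7-dihydroxy-3-[2-hydroxy-5-(5-hydroxy-7-methoxy-4-oxo-4H-chromen-2-yl)phenyl]-2-(4-hydroxyphenyl)chroman-4-one (CNP0361110.2; 2,3-trans) | COc1cc(O)c2c(=O)cc(-c3ccc(O)c([C@H]4C(=O)c5c(O)cc(O)cc5O[C@@H]4c4ccc(O)cc4)c3)oc2c1 | target

## Step count and risks

Total steps: 5. Longest linear sequence: 4 steps (4 + 5 → 8 → 9 → 11 → 12, steps 2 to 5).

**Step 4 is the most likely to fail.** The aryl-zinc carries an ortho silyloxy group and the bromide is a hindered secondary centre. Competing paths are loss of HBr to the flavone, zinc enolate formation with opening of the pyranone ring, and slow zinc insertion into the electron-rich iodide. The fallback inverts the roles of the two halves. It sets out from 9, partnered with enol silane 2, which is now isolated cold by a non-aqueous work-up after the silylation half of step 1. Compound 9 is oxidised in the presence of mesitylene (mCPBA, TsOH·H2O, CH2Cl2/CF3CH2OH, rt) to the aryl(mesityl)iodonium tosylate F1, an aryl-cation equivalent. F1 then arylates the nucleophilic C3 of 2 under Cu(OTf)2 catalysis (CH2Cl2, rt), by analogy with copper-catalysed arylations of enol silanes by diaryliodonium salts. The aryl group enters anti to the C2 aryl group, and the fallback comes back to the route at 11.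

**Step 1 is the second risk.** The 4-O/5-O peri pair of silyl groups may slow enol silane formation, which would let NBS brominate ring A. The free 4'-OH next to an amine can also open the ring through the para-quinone methide and erode the ee. The fallback changes both the protecting groups and the way bromine is introduced. It sets out from 1. Ac2O in pyridine (too weak a base to form a phenoxide) gives (S)-naringenin triacetate F2. The three acetoxy groups deactivate ring A, so CuBr2 in refluxing EtOAc/CHCl3 brominates the ketone through its enol under acidic conditions to the 2,3-trans 3-bromo triacetate F3. F3 takes the place of 3 in step 4 and gives the coupled triacetate bis-silyl ether F4. Acidic methanolysis (HCl in MeOH, 40 °C) removes the acetates and silyl groups together, so the fallback comes back to the route at 12.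

**Step 2 is the third risk.** The unprotected phenols slow the aldol step (phenoxide-deactivated aldehyde, doubly ortho-substituted ketone), and I2/DMSO can iodinate ring A or move the aryl iodine. The fallback replaces the aldol/oxidation sequence by an acylation/cyclodehydration (Baker–Venkataraman-type) sequence. It sets out from 4. Commercial methyl 4-hydroxy-3-iodobenzoate is silylated (TBSCl, imidazole, DMF) to methyl 4-(tert-butyldimethylsilyloxy)-3-iodobenzoate F5. Compound 4 is converted with LiN(SiMe3)2 (4 equiv, THF, −78 °C) into its trilithio derivative and C-acylated by F5 (Claisen condensation, −78 °C → rt) to the β-diketone F6. AcOH with catalytic H2SO4 at 95 °C cyclodehydrates F6 and cleaves the silyl ether, and the fallback comes back to the route at 8.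

## Further compounds

F1 | step 4 | {2-(tert-butyldimethylsilyloxy)-5-[5-(tert-butyldimethylsilyloxy)-7-methoxy-4-oxo-4H-chromen-2-yl]phenyl}(2,4,6-trimethylphenyl)iodonium tosylate | COc1cc(O[Si](C)(C)C(C)(C)C)c2c(=O)cc(-c3ccc(O[Si](C)(C)C(C)(C)C)c([I+]c4c(C)cc(C)cc4C)c3)oc2c1.Cc1ccc(cc1)S(=O)(=O)[O-]
F2 | step 1 | (2S)-5,7-diacetoxy-2-(4-acetoxyphenyl)chroman-4-one ((S)-naringenin triacetate) | C1C(=O)c2c(OC(C)=O)cc(OC(C)=O)cc2O[C@@H]1c1ccc(OC(C)=O)cc1
F3 | step 1 | (2R,3R)-5,7-diacetoxy-2-(4-acetoxyphenyl)-3-bromochroman-4-one (2,3-trans) | Br[C@H]1C(=O)c2c(OC(C)=O)cc(OC(C)=O)cc2O[C@@H]1c1ccc(OC(C)=O)cc1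
F4 | step 1 | (2S,3R)-5,7-diacetoxy-2-(4-acetoxyphenyl)-3-{2-(tert-butyldimethylsilyloxy)-5-[5-(tert-butyldimethylsilyloxy)-7-methoxy-4-oxo-4H-chromen-2-yl]phenyl}chroman-4-one (2,3-trans) | COc1cc(O[Si](C)(C)C(C)(C)C)c2c(=O)cc(-c3ccc(O[Si](C)(C)C(C)(C)C)c([C@H]4C(=O)c5c(OC(C)=O)cc(OC(C)=O)cc5O[C@@H]4c4ccc(OC(C)=O)cc4)c3)oc2c1
F5 | step 2 | methyl 4-(tert-butyldimethylsilyloxy)-3-iodobenzoate | COC(=O)c1ccc(O[Si](C)(C)C(C)(C)C)c(I)c1
F6 | step 2 | 1-(2,6-dihydroxy-4-methoxyphenyl)-3-[4-(tert-butyldimethylsilyloxy)-3-iodophenyl]propane-1,3-dione | COc1cc(O)c(C(=O)CC(=O)c2ccc(O[Si](C)(C)C(C)(C)C)c(I)c2)c(O)c1
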